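**Retrosynthetic overview**
1. The lower unit (all-cis 2-(4-hydroxyphenyl)chroman-3,4-diol) is opened at C3–C4 of its pyran ring C. The cis-diol C3(OH)–C4(OH), held between C2–O1 and C4a of ring A, is read as two aldehydes (salicylaldehyde CHO = C4, α-aryloxy aldehyde = C3) that a SmI2 pinacol cyclization joins; the acid-labile benzylic diol is thus made after all acid chemistry.
2. The C4(upper)–C6(lower) bond is made one stage earlier by Friedel–Crafts capture of the upper flavan-4-yl cation by the still open-chain lower fragment (both carbinols masked as acetates).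
3. The upper 2,3-cis unit comes from the same C3–C4 pinacol closure of a sister dialdehyde; its C4–OH is spent as the leaving group.
4. Both dialdehydes come from one salicylaldehyde (3) and an (S)-mandelate (Mitsunobu etherification with inversion sets C2), followed by reduction and oxidation.
5. Ring order: upper ring C (step 8), interflavan bond (step 14), lower ring C (step 17), global debenzylation (step 18).

Key step: step 17

Assumption: compounds 1, 4, 5 and 13 are purchased, and the SmI2 cyclizations (steps 8 and 17) are taken to pass through a transition state in which one trivalent samarium ion bridges both oxygen atoms.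
Convention: flavan numbering (O1, C2, C3, C4; ring A fused, ring C = pyran ring, ring B = 2-aryl); "upper unit" = the 4-aryl-flavan-3-ol half, "lower unit" = the flavan-3,4-diol half. In the benzylated dimers 20–23 the upper C4 has the descriptor R; in phenol 24 the same geometry is S, because the substituent priorities change.

**Route**

Step 1
Reactants: 1 2,3,4-trihydroxybenzaldehyde
Product: 2 2,3,4-tris(benzyloxy)benzaldehyde
Conditions: BnBr (3.5 equiv), K2CO3, DMF, 60 °C
Reagents that add atoms: benzyl bromide BrCc1ccccc1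
Why: Williamson ether synthesis on all three phenols; no stereocentre is involved.

Step 2
Reactants: 2 2,3,4-tris(benzyloxy)benzaldehyde
Product: 3 3,4-bis(benzyloxy)-2-hydroxybenzaldehyde
Conditions: MgBr2·OEt2 (1.2 equiv), toluene/Et2O, 80 °C; then 1 M HCl
Reagents that add atoms: none
Why: Chelation-assisted Lewis-acid dealkylation: only the benzyl ether ortho to the formyl group can bind magnesium together with the carbonyl oxygen, so bromide should remove this benzyl group alone.

Step 3
Reactants: 4 1,2-bis(benzyloxy)-4-bromobenzene; 5 dimethyl oxalate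
Product: 7 methyl [3,4-bis(benzyloxy)phenyl](oxo)acetate, via aryl Grignard reagent 6 (not isolated)
Conditions: Mg, THF, 40 °C; then added to 5 (2 equiv), THF, −78 °C; 1 M HCl
Reagents that add atoms: none
Why: Grignard acylation of an oxalate diester; inverse addition at −78 °C keeps the magnesium hemiketal intact until work-up, so the keto ester should not be attacked twice.

Step 4
Reactants: 7 methyl [3,4-bis(benzyloxy)phenyl](oxo)acetate
Product: 8 methyl (2S)-[3,4-bis(benzyloxy)phenyl](hydroxy)acetate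
Conditions: RuCl[(R,R)-TsDPEN](p-cymene) (1 mol%), HCO2H/Et3N 5:2, DMF, 25 °C
Reagents that add atoms: none
Why: Noyori asymmetric transfer hydrogenation of an aryl α-keto ester; the aryl ring is recognised by the η6-arene ligand as in aryl ketones, and the (R,R)-catalyst should deliver hydride to the face that gives the (S)-carbinol (the centre that becomes upper C2 after inversion).

Step 5
Reactants: 3 3,4-bis(benzyloxy)-2-hydroxybenzaldehyde; 8 methyl (2S)-[3,4-bis(benzyloxy)phenyl](hydroxy)acetate
Product: 9 methyl (2R)-[2,3-bis(benzyloxy)-6-formylphenoxy][3,4-bis(benzyloxy)phenyl]acetate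
Conditions: PPh3, DIAD, toluene, 0 → 25 °C
Reagents that add atoms: none
Why: Mitsunobu etherification; the acidic ortho-formyl phenol displaces the activated carbinol oxygen by SN2 at a carbon whose cation is disfavoured by the ester, so the centre should invert cleanly to (R) (upper C2).

Step 6
Reactants: 9 methyl (2R)-[2,3-bis(benzyloxy)-6-formylphenoxy][3,4-bis(benzyloxy)phenyl]acetate
Product: 10 (2R)-2-[2,3-bis(benzyloxy)-6-(hydroxymethyl)phenoxy]-2-[3,4-bis(benzyloxy)phenyl]ethan-1-ol
Conditions: i-Bu2AlH (4.5 equiv), CH2Cl2, −78 → 0 °C; aq. potassium sodium tartrate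
Reagents that add atoms: none
Why: Hydride reduction of the aryl aldehyde and the ester to two primary alcohols at low temperature, which leaves the ether stereocentre untouched.

Step 7
Reactants: 10 (2R)-2-[2,3-bis(benzyloxy)-6-(hydroxymethyl)phenoxy]-2-[3,4-bis(benzyloxy)phenyl]ethan-1-ol
Product: 11 3,4-bis(benzyloxy)-2-{(1R)-1-[3,4-bis(benzyloxy)phenyl]-2-oxoethoxy}benzaldehyde
Conditions: Dess–Martin periodinane (2.4 equiv), pyridine, CH2Cl2, 0 °C; used at once
Reagents that add atoms: none
Why: Dess–Martin oxidation of both primary alcohols under buffered, non-basic conditions, chosen because the α-aryl-α-aryloxy aldehyde is configurationally labile towards base.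

Step 8
Reactants: 11 3,4-bis(benzyloxy)-2-{(1R)-1-[3,4-bis(benzyloxy)phenyl]-2-oxoethoxy}benzaldehyde
Product: 12 (2R,3R,4R)-7,8-bis(benzyloxy)-2-[3,4-bis(benzyloxy)phenyl]chromane-3,4-diol (all-cis)
Conditions: SmI2 (2.5 equiv, 0.1 M in THF), THF (0.01 M), −78 → −40 °C; sat. aq. NaHCO3
Reagents that add atoms: none
Why: SmI2 pinacol cyclization as reasoned for step 17: the samarium-bridged ketyl addition closes ring C as the cis-diol and the equatorial 2-aryl group places the axial C3–O on its own side (2,3-cis), while the configuration at C4 is of no consequence because this carbinol is ionised in step 14.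

Step 9
Reactants: 13 1-(benzyloxy)-4-bromobenzene; 5 dimethyl oxalate
Product: 15 methyl [4-(benzyloxy)phenyl](oxo)acetate, via aryl Grignard reagent 14 (not isolated)
Conditions: Mg, THF, 40 °C; then added to 5 (2 equiv), THF, −78 °C; 1 M HCl
Reagents that add atoms: none
Why: Grignard acylation of dimethyl oxalate under the inverse-addition conditions of step 3.

Step 10
Reactants: 15 methyl [4-(benzyloxy)phenyl](oxo)acetate
Product: 16 methyl (2S)-[4-(benzyloxy)phenyl](hydroxy)acetate
Conditions: RuCl[(R,R)-TsDPEN](p-cymene) (1 mol%), HCO2H/Et3N 5:2, DMF, 25 °C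
Reagents that add atoms: none
Why: Noyori asymmetric transfer hydrogenation with the same facial sense as in step 4, which should give the (S)-carbinol (future lower C2 after inversion).

Step 11
Reactants: 3 3,4-bis(benzyloxy)-2-hydroxybenzaldehyde; 16 methyl (2S)-[4-(benzyloxy)phenyl](hydroxy)acetate
Product: 17 methyl (2R)-[2,3-bis(benzyloxy)-6-formylphenoxy][4-(benzyloxy)phenyl]acetate
Conditions: PPh3, DIAD, toluene, 0 → 25 °C
Reagents that add atoms: none
Why: Mitsunobu etherification with SN2 inversion at the ester-flanked benzylic carbon, which sets lower C2 as (R).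

Step 12
Reactants: 17 methyl (2R)-[2,3-bis(benzyloxy)-6-formylphenoxy][4-(benzyloxy)phenyl]acetate
Product: 18 (2R)-2-[2,3-bis(benzyloxy)-6-(hydroxymethyl)phenoxy]-2-[4-(benzyloxy)phenyl]ethan-1-ol
Conditions: i-Bu2AlH (4.5 equiv), CH2Cl2, −78 → 0 °C; aq. potassium sodium tartrate
Reagents that add atoms: none
Why: Hydride reduction of aldehyde and ester to the diol; this removes the ring-deactivating formyl group before the Friedel–Crafts step.

Step 13
Reactants: 18 (2R)-2-[2,3-bis(benzyloxy)-6-(hydroxymethyl)phenoxy]-2-[4-(benzyloxy)phenyl]ethan-1-ol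
Product: 19 (2R)-2-[6-(acetoxymethyl)-2,3-bis(benzyloxy)phenoxy]-2-[4-(benzyloxy)phenyl]ethyl acetate
Conditions: Ac2O, pyridine, DMAP (cat.), CH2Cl2, 0 → 25 °C
Reagents that add atoms: acetic anhydride CC(=O)OC(C)=O
Why: Acylation of both primary alcohols; the acetates keep the benzylic carbinol from ionising or etherifying in step 14 while the ring stays nucleophilic.

Step 14
Reactants: 12 (2R,3R,4R)-7,8-bis(benzyloxy)-2-[3,4-bis(benzyloxy)phenyl]chromane-3,4-diol; 19 (2R)-2-[6-(acetoxymethyl)-2,3-bis(benzyloxy)phenoxy]-2-[4-(benzyloxy)phenyl]ethyl acetate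
Product: 20 diacetate 19 bearing at C4 of its phenoxy ring (para to the ether oxygen) the (2R,3R,4R)-7,8-bis(benzyloxy)-2-[3,4-bis(benzyloxy)phenyl]-3-hydroxychroman-4-yl group (2,3-cis-3,4-trans)
Conditions: Bi(OTf)3 (10 mol%), 19 (3 equiv, excess recovered), 4 Å MS, CH2Cl2, −40 → 0 °C
Reagents that add atoms: none
Why: Dehydrative Friedel–Crafts alkylation (the interflavan bond formation of proanthocyanidin synthesis): Bi(OTf)3 ionises the benzylic C4–OH of 12 to a cation stabilised by O1 and the para 7-benzyloxy group, and 19 attacks through its only doubly activated ring carbon (para to the ether oxygen, ortho to a benzyloxy group) on the face anti to the 3-OH and the 2-aryl group, which sets upper C4 as 3,4-trans.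

Step 15
Reactants: 20 the diacetate dimer
Product: 21 the corresponding triol: (2R)-2-[4-(benzyloxy)phenyl]-2-{2,3-bis(benzyloxy)-6-(hydroxymethyl)-4-[upper chroman-4-yl]phenoxy}ethan-1-ol, upper 3-OH free
Conditions: K2CO3 (cat.), MeOH/THF, 25 °C
Reagents that add atoms: none
Why: Base-catalysed transesterification of the two acetates; no centre is acidic at this oxidation level.

Step 16
Reactants: 21 the triol
Product: 22 the dialdehyde: 3,4-bis(benzyloxy)-2-{(1R)-1-[4-(benzyloxy)phenyl]-2-oxoethoxy}-5-[upper chroman-4-yl]benzaldehyde, upper 3-OH free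
Conditions: TEMPO (20 mol%), PhI(OAc)2 (2.4 equiv), CH2Cl2, 0 → 25 °C; used at once
Reagents that add atoms: none
Why: Oxoammonium (TEMPO/PhI(OAc)2) oxidation, which takes primary alcohols and leaves the hindered axial secondary 3-OH of the upper unit; the non-basic medium protects the labile C2 centre.

Step 17
Reactants: 22 the dialdehyde
Product: 23 (2R,3R,4R)-7,8-bis(benzyloxy)-2-[4-(benzyloxy)phenyl]-6-{(2R,3R,4R)-7,8-bis(benzyloxy)-2-[3,4-bis(benzyloxy)phenyl]-3-hydroxychroman-4-yl}chromane-3,4-diol (lower unit all-cis)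
Conditions: SmI2 (2.5 equiv, 0.1 M in THF), THF (0.01 M), −78 → −40 °C; sat. aq. NaHCO3
Reagents that add atoms: none
Why: SmI2 reduces the aromatic aldehyde (C4) first to a benzylic ketyl on trivalent samarium, which adds to the samarium-coordinated α-aryloxy aldehyde carbon C3 and is reduced again to a cyclic samarium diolate that water opens to the diol; this is the pinacol cyclization of 1,6-dialdehydes to cis-cyclohexane-1,2-diols, transposed to an O-tethered substrate and already run once in step 8. Ring C closes in the 6-exo-trig mode (ketyl carbon in the ring, attacked C=O exocyclic). C3 and C4 should come out cis because one samarium ion bridges both oxygens in the transition state. Their absolute sense is dictated by the mandelate-derived C2: the 2-aryl group sits equatorial in the half-chair, the planar ketyl keeps its O–Sm on the open side away from O1 (the inside position under the folding tether can only hold H) so that it becomes the pseudo-equatorial C4–O, and the bridged C3–O must then be axial, on the side of the 2-aryl group, which gives the all-cis (2R,3R,4R) array. The step needs electron transfer to the aryl aldehyde only, so that no C3 ketyl or carbanion expels the β-aryloxide, and cyclization instead of dimerization; the lower reduction potential of the salicylaldehyde unit, the absence of HMPA, the measured SmI2 charge at −78 °C and high dilution should secure this, while the benzyl ethers and the free upper 3-OH are inert.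

Step 18
Reactants: 23 the hepta-O-benzyl ether
Product: 24 (2R,3R,4R)-6-[(2R,3R,4S)-2-(3,4-dihydroxyphenyl)-3,7,8-trihydroxychroman-4-yl]-2-(4-hydroxyphenyl)chromane-3,4,7,8-tetrol (target)
Conditions: H2 (1 atm), Pd(OH)2/C, THF/MeOH 1:1, 25 °C; filtration under argon, freeze-drying
Reagents that add atoms: none
Why: Hydrogenolysis of the seven benzyl ethers under neutral conditions, in which the benzylic C2–O1 bonds, the C4–OH and the interflavan bond should survive because no acid is present.

**Compound list**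
1 | 2,3,4-trihydroxybenzaldehyde | O=Cc1ccc(O)c(O)c1O | starting material
2 | 2,3,4-tris(benzyloxy)benzaldehyde | O=Cc1ccc(OCc2ccccc2)c(OCc2ccccc2)c1OCc1ccccc1 | intermediate
3 | 3,4-bis(benzyloxy)-2-hydroxybenzaldehyde | O=Cc1ccc(OCc2ccccc2)c(OCc2ccccc2)c1O | intermediate
4 | 1,2-bis(benzyloxy)-4-bromobenzene | Brc1ccc(OCc2ccccc2)c(OCc2ccccc2)c1 | starting material
5 | dimethyl oxalate | COC(=O)C(=O)OC | starting material
6 | [3,4-bis(benzyloxy)phenyl]magnesium bromide | Br[Mg]c1ccc(OCc2ccccc2)c(OCc2ccccc2)c1 | intermediate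
7 | methyl [3,4-bis(benzyloxy)phenyl](oxo)acetate | COC(=O)C(=O)c1ccc(OCc2ccccc2)c(OCc2ccccc2)c1 | intermediate
8 | methyl (2S)-[3,4-bis(benzyloxy)phenyl](hydroxy)acetate | COC(=O)[C@@H](O)c1ccc(OCc2ccccc2)c(OCc2ccccc2)c1 | intermediate
9 | methyl (2R)-[2,3-bis(benzyloxy)-6-formylphenoxy][3,4-bis(benzyloxy)phenyl]acetate | COC(=O)[C@H](Oc1c(C=O)ccc(OCc2ccccc2)c1OCc1ccccc1)c1ccc(OCc2ccccc2)c(OCc2ccccc2)c1 | intermediate
10 | (2R)-2-[2,3-bis(benzyloxy)-6-(hydroxymethyl)phenoxy]-2-[3,4-bis(benzyloxy)phenyl]ethan-1-ol | OC[C@H](Oc1c(CO)ccc(OCc2ccccc2)c1OCc1ccccc1)c1ccc(OCc2ccccc2)c(OCc2ccccc2)c1 | intermediate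
11 | 3,4-bis(benzyloxy)-2-{(1R)-1-[3,4-bis(benzyloxy)phenyl]-2-oxoethoxy}benzaldehyde | O=C[C@H](Oc1c(C=O)ccc(OCc2ccccc2)c1OCc1ccccc1)c1ccc(OCc2ccccc2)c(OCc2ccccc2)c1 | intermediate
12 | (2R,3R,4R)-7,8-bis(benzyloxy)-2-[3,4-bis(benzyloxy)phenyl]chromane-3,4-diol (all-cis) | C(c1ccccc1)Oc1ccc([C@H]2Oc3c(ccc(OCc4ccccc4)c3OCc3ccccc3)[C@@H](O)[C@H]2O)cc1OCc1ccccc1 | intermediate
13 | 1-(benzyloxy)-4-bromobenzene | Brc1ccc(OCc2ccccc2)cc1 | starting material
14 | [4-(benzyloxy)phenyl]magnesium bromide | Br[Mg]c1ccc(OCc2ccccc2)cc1 | intermediate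
15 | methyl [4-(benzyloxy)phenyl](oxo)acetate | COC(=O)C(=O)c1ccc(OCc2ccccc2)cc1 | intermediate
16 | methyl (2S)-[4-(benzyloxy)phenyl](hydroxy)acetate | COC(=O)[C@@H](O)c1ccc(OCc2ccccc2)cc1 | intermediate
17 | methyl (2R)-[2,3-bis(benzyloxy)-6-formylphenoxy][4-(benzyloxy)phenyl]acetate | COC(=O)[C@H](Oc1c(C=O)ccc(OCc2ccccc2)c1OCc1ccccc1)c1ccc(OCc2ccccc2)cc1 | intermediate
18 | (2R)-2-[2,3-bis(benzyloxy)-6-(hydroxymethyl)phenoxy]-2-[4-(benzyloxy)phenyl]ethan-1-ol | OC[C@H](Oc1c(CO)ccc(OCc2ccccc2)c1OCc1ccccc1)c1ccc(OCc2ccccc2)cc1 | intermediate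
19 | (2R)-2-[6-(acetoxymethyl)-2,3-bis(benzyloxy)phenoxy]-2-[4-(benzyloxy)phenyl]ethyl acetate | CC(=O)OC[C@H](Oc1c(COC(C)=O)ccc(OCc2ccccc2)c1OCc1ccccc1)c1ccc(OCc2ccccc2)cc1 | intermediate
20 | diacetate 19 bearing at C4 of the phenoxy ring the (2R,3R,4R)-7,8-bis(benzyloxy)-2-[3,4-bis(benzyloxy)phenyl]-3-hydroxychroman-4-yl group (2,3-cis-3,4-trans) | CC(=O)OC[C@H](Oc1c(COC(C)=O)cc([C@H]2c3ccc(OCc4ccccc4)c(OCc4ccccc4)c3O[C@H](c3ccc(OCc4ccccc4)c(OCc4ccccc4)c3)[C@@H]2O)c(OCc2ccccc2)c1OCc1ccccc1)c1ccc(OCc2ccccc2)cc1 | intermediate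
21 | triol from 20 (both acetates removed; upper 3-OH free) | OC[C@H](Oc1c(CO)cc([C@H]2c3ccc(OCc4ccccc4)c(OCc4ccccc4)c3O[C@H](c3ccc(OCc4ccccc4)c(OCc4ccccc4)c3)[C@@H]2O)c(OCc2ccccc2)c1OCc1ccccc1)c1ccc(OCc2ccccc2)cc1 | intermediate
22 | dialdehyde from 21: 3,4-bis(benzyloxy)-2-{(1R)-1-[4-(benzyloxy)phenyl]-2-oxoethoxy}-5-[(2R,3R,4R)-7,8-bis(benzyloxy)-2-[3,4-bis(benzyloxy)phenyl]-3-hydroxychroman-4-yl]benzaldehyde | O=C[C@H](Oc1c(C=O)cc([C@H]2c3ccc(OCc4ccccc4)c(OCc4ccccc4)c3O[C@H](c3ccc(OCc4ccccc4)c(OCc4ccccc4)c3)[C@@H]2O)c(OCc2ccccc2)c1OCc1ccccc1)c1ccc(OCc2ccccc2)cc1 | intermediate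
23 | (2R,3R,4R)-7,8-bis(benzyloxy)-2-[4-(benzyloxy)phenyl]-6-{(2R,3R,4R)-7,8-bis(benzyloxy)-2-[3,4-bis(benzyloxy)phenyl]-3-hydroxychroman-4-yl}chromane-3,4-diol (hepta-O-benzyl ether of the target) | C(c1ccccc1)Oc1ccc([C@H]2Oc3c(cc([C@H]4c5ccc(OCc6ccccc6)c(OCc6ccccc6)c5O[C@H](c5ccc(OCc6ccccc6)c(OCc6ccccc6)c5)[C@@H]4O)c(OCc4ccccc4)c3OCc3ccccc3)[C@@H](O)[C@H]2O)cc1 | intermediate
24 | (2R,3R,4R)-6-[(2R,3R,4S)-2-(3,4-dihydroxyphenyl)-3,7,8-trihydroxychroman-4-yl]-2-(4-hydroxyphenyl)chromane-3,4,7,8-tetrol | Oc1ccc([C@H]2Oc3c(cc([C@H]4c5ccc(O)c(O)c5O[C@H](c5ccc(O)c(O)c5)[C@@H]4O)c(O)c3O)[C@@H](O)[C@H]2O)cc1 | target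

**Step count and risks**
Total step count: 18. Longest linear sequence: 11 steps (1, 2, 5, 6, 7, 8, 14, 15, 16, 17, 18).

Steps most likely to fail:

Step 17 (and its rehearsal, step 8). What may go wrong is poor facial selectivity at the α-aryloxy aldehyde, so that the C3–O bond ends up anti to the 2-aryl group. The fallback hands stereocontrol at the lower unit to a cis-hydrogenation and sets out from dialdehyde 22. The SmI2 ring closure is run without regard to selectivity, and the crude diols, among them the 2,3-trans-3,4-cis diol F1, are oxidised at the benzylic carbinol with MnO2 in CH2Cl2 to the trans-dihydroflavonol F2. I2 and KOAc in AcOH at 90 °C dehydrogenate this to the flavonol F3. Hydrogenation (H2, Pd(OH)2/C then PtO2, EtOH/THF) removes the benzyl groups and adds hydrogen to one face of the pyranone, which is the classical entry to all-cis flavan-3,4-diols. Both faces react, so target 24 forms together with the lower-unit (2S,3S,4S) diastereomer F4; the two are diastereomers because of the upper unit and are separated by reversed-phase HPLC. The fallback comes back to the route at 24.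

Step 14. What may go wrong is self-condensation of the flavan-4-yl cation with the A ring of a second molecule of 12, or ionisation of the benzylic acetate of 19 by the Lewis acid. The fallback changes the donor and its mode of activation and sets out from diol 12. Benzyl mercaptan with a catalytic amount of AcOH gives the 4-thioether F5 (the thiol enters anti to the 3-OH), which is isolated and purified. With 19 and AgBF4 in THF at 0 °C the thiophilic silver salt releases the same cation without a Lewis acid that could touch the acetates. The fallback comes back at 20.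

Step 11 (and step 5). What may go wrong is slow etherification of the hindered, hydrogen-bonded phenol and partial loss of configuration at the benzylic carbon. The fallback makes the C2–O1 bond by an enantioselective carbene O–H insertion and sets out from phenol 3. Diazo ester F6, made from purchased methyl [4-(benzyloxy)phenyl]acetate by diazo transfer (4-acetamidobenzenesulfonyl azide, DBU, MeCN), is inserted into the O–H bond of 3 with PdCl2(PhCN)2, a chiral spiro-bisoxazoline ligand and NaB[3,5-(CF3)2C6H3]4 in CHCl3 at 25 °C; the ligand enantiomer is chosen for the (R)-ether. The fallback comes back at 17.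

**Further compounds**
F1 | step 17 | C3,C4-epimer of 23 with a (2R,3S,4S) lower unit (2,3-trans-3,4-cis) | C(c1ccccc1)Oc1ccc([C@H]2Oc3c(cc([C@H]4c5ccc(OCc6ccccc6)c(OCc6ccccc6)c5O[C@H](c5ccc(OCc6ccccc6)c(OCc6ccccc6)c5)[C@@H]4O)c(OCc4ccccc4)c3OCc3ccccc3)[C@H](O)[C@@H]2O)cc1
F2 | step 17 | trans-dihydroflavonol: lower unit (2R,3R)-3-hydroxychroman-4-one, otherwise as 23 | C(c1ccccc1)Oc1ccc([C@H]2Oc3c(cc([C@H]4c5ccc(OCc6ccccc6)c(OCc6ccccc6)c5O[C@H](c5ccc(OCc6ccccc6)c(OCc6ccccc6)c5)[C@@H]4O)c(OCc4ccccc4)c3OCc3ccccc3)C(=O)[C@@H]2O)cc1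
F3 | step 17 | flavonol: lower unit 7,8-bis(benzyloxy)-2-[4-(benzyloxy)phenyl]-3-hydroxy-4H-chromen-4-one bearing the upper chroman-4-yl group at C6 | O=c1c(O)c(-c2ccc(OCc3ccccc3)cc2)oc2c(OCc3ccccc3)c(OCc3ccccc3)c([C@H]3c4ccc(OCc5ccccc5)c(OCc5ccccc5)c4O[C@H](c4ccc(OCc5ccccc5)c(OCc5ccccc5)c4)[C@@H]3O)cc12
F4 | step 17 | diastereomer of 24 with a (2S,3S,4S) lower unit | Oc1ccc([C@@H]2Oc3c(cc([C@H]4c5ccc(O)c(O)c5O[C@H](c5ccc(O)c(O)c5)[C@@H]4O)c(O)c3O)[C@H](O)[C@@H]2O)cc1
F5 | step 14 | (2R,3S,4S)-4-(benzylsulfanyl)-7,8-bis(benzyloxy)-2-[3,4-bis(benzyloxy)phenyl]chroman-3-ol (2,3-cis-3,4-trans) | C(c1ccccc1)S[C@H]1c2ccc(OCc3ccccc3)c(OCc3ccccc3)c2O[C@H](c2ccc(OCc3ccccc3)c(OCc3ccccc3)c2)[C@@H]1O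
F6 | step 11 | methyl [4-(benzyloxy)phenyl](diazo)acetate | COC(=O)C(=[N+]=[N-])c1ccc(OCc2ccccc2)cc1
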